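**Retrosynthetic overview**
- Target ⇐ tricyclic deoxy lactone (E‑C4=C5 alkene) by a last, substrate‑controlled peracid epoxidation.
- Deoxy lactone ⇐ allylic bromide/enal (key step): the acrylate β‑carbon C7 is made nucleophilic as a 2‑(methoxycarbonyl)allylchromium (ester homoenolate equivalent) and adds to the enal carbon C6, joining two acceptor carbons; this closes the nine‑membered oxacycle, then the γ‑lactone.
- Allylic bromide ⇐ alkynediol mono‑tiglate: oxolane ring by palladium cyclisation–methoxycarbonylation (C7–O and C11–C12).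
- Alkynediol ⇐ 1,2‑diketone + ynone enol silane: copper–bis(oxazoline) aldol (C9–C10, sets C10), then ruthenium transfer hydrogenation (sets C8).
- Diketone ⇐ geranyl acetate (ozonolysis) + acetyl anion equivalent. Ring order: oxolane → nine‑membered ring and lactone → epoxide.

Assumption: the SMILES is read as the (4R,5R,6R,7S,8S,10R) tiglate [(E)‑2‑methylbut‑2‑enoate]; atom labels used below are C1 (ketone), C2, C3, C4/C5 (epoxide, C4 bears CH3), C6 (lactone O–CH), C7 (spiro carbon with the ether O), C8 (ester‑bearing CH), C9, C10 (ether carbon with CH3), C11/C12/C13 (lactone α‑carbon, carbonyl, exo‑methylene).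

**Step 1**
Reactants: 1 geranyl acetate
Product: 3 (2E)-3-methyl-6-oxohex-2-en-1-yl acetate, via secondary ozonide 2 (not isolated)
Conditions: O3 (1.0 equiv), CH2Cl2, −78 °C; then Me2S, −78 °C to rt
Reagents that add atoms: ozone, [O-][O+]=O
Why: Ozonolysis with reductive work‑up cleaves only the electron‑rich terminal trisubstituted alkene, because the 2,3‑alkene is deactivated by the allylic acetate; no stereocentre is formed and the E‑alkene is kept.

**Step 2**
Reactants: 3 (2E)-3-methyl-6-oxohex-2-en-1-yl acetate; 4 ethyl vinyl ether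
Product: 6 (2E)-6-hydroxy-3-methyl-7-oxooct-2-en-1-yl acetate (racemic carbinol), via enol ether adduct 5 (not isolated)
Conditions: 4 (3 equiv), t-BuLi (1.2 equiv), THF, −78 to 0 °C; then 3, −78 °C; then 1 M HCl, 0 °C
Reagents that add atoms: water, O
Why: 1‑Ethoxyvinyllithium (an acetyl anion equivalent made by α‑lithiation of 4) adds 1,2 to the aldehyde faster than to the acetate at −78 °C, and dilute acid hydrolyses the enol ether to the methyl ketone; the new carbinol centre is racemic and is removed in step 3.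

**Step 3**
Reactants: 6 (2E)-6-hydroxy-3-methyl-7-oxooct-2-en-1-yl acetate
Product: 7 (2E)-3-methyl-6,7-dioxooct-2-en-1-yl acetate
Conditions: Dess–Martin periodinane, CH2Cl2, rt
Reagents that add atoms: none
Why: Dess–Martin oxidation of the acyloin gives the 1,2‑diketone without touching the alkene or the acetate; the only stereocentre disappears.

**Step 4**
Reactants: 8 tert-butyldimethyl(prop-2-yn-1-yloxy)silane; 9 acetyl chloride
Product: 10 5-[(tert-butyldimethylsilyl)oxy]pent-3-yn-2-one
Conditions: PdCl2(PPh3)2 (2 mol%), CuI (4 mol%), Et3N (1.1 equiv), THF, rt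
Reagents that add atoms: none
Why: Copper‑cocatalysed acyl Sonogashira coupling of the terminal alkyne with the acid chloride gives the ynone directly; no stereocentre.

**Step 5**
Reactants: 10 5-[(tert-butyldimethylsilyl)oxy]pent-3-yn-2-one
Product: 11 tert-butyldimethyl({4-[(trimethylsilyl)oxy]pent-4-en-2-yn-1-yl}oxy)silane
Conditions: TMSOTf, Et3N, Et2O, 0 °C
Reagents that add atoms: trimethylsilyl trifluoromethanesulfonate, C[Si](C)(C)OS(=O)(=O)C(F)(F)F
Why: Soft enolisation (silyl triflate/amine) of the methyl ketone, whose only α‑hydrogens are on CH3, gives the 2‑silyloxy enyne needed for a Mukaiyama aldol; no stereocentre.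

**Step 6**
Reactants: 7 (2E)-3-methyl-6,7-dioxooct-2-en-1-yl acetate; 11 tert-butyldimethyl({4-[(trimethylsilyl)oxy]pent-4-en-2-yn-1-yl}oxy)silane
Product: 13 (2E,7R)-12-[(tert-butyldimethylsilyl)oxy]-7-hydroxy-3,7-dimethyl-6,9-dioxododec-2-en-10-yn-1-yl acetate, via trimethylsilyl ether 12 (not isolated)
Conditions: Cu(OTf)2 (10 mol%), 2,2'-(propane-2,2-diyl)bis[(4R)-4-tert-butyl-4,5-dihydrooxazole] (11 mol%), THF, −78 °C; then 1 M HCl, THF, 0 °C
Reagents that add atoms: none
Why: Evans‑type enantioselective Mukaiyama aldol in which the 1,2‑diketone binds divalent copper as a bidentate chelate, the enol silane attacks the less hindered acetyl carbonyl (C10) on the face left open by the (R,R) ligand, setting C10 as R, and acid removes the transferred silyl group.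

**Step 7**
Reactants: 13 (2E,7R)-12-[(tert-butyldimethylsilyl)oxy]-7-hydroxy-3,7-dimethyl-6,9-dioxododec-2-en-10-yn-1-yl acetate
Product: 14 (2E,7R,9S)-12-[(tert-butyldimethylsilyl)oxy]-7,9-dihydroxy-3,7-dimethyl-6-oxododec-2-en-10-yn-1-yl acetate
Conditions: Ru[(S,S)-TsDPEN](p-cymene) (2 mol%), i-PrOH, rt
Reagents that add atoms: none
Why: Noyori asymmetric transfer hydrogenation reduces the alkynyl ketone far faster than the hindered dialkyl ketone and, with the (S,S) catalyst, sets C8 as S (1,3‑syn to the C10 hydroxyl) under reagent control, while the base‑free catalyst suppresses retro‑aldol and oxa‑Michael side reactions.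

**Step 8**
Reactants: 14 (2E,7R,9S)-12-[(tert-butyldimethylsilyl)oxy]-7,9-dihydroxy-3,7-dimethyl-6-oxododec-2-en-10-yn-1-yl acetate
Product: 15 (4S,6R,10E)-1-[(tert-butyldimethylsilyl)oxy]-4,6,12-trihydroxy-6,10-dimethyldodec-10-en-2-yn-7-one
Conditions: K2CO3 (0.2 equiv), MeOH, 0 °C
Reagents that add atoms: none
Why: Base‑catalysed transesterification removes the only ester present at this stage (the primary allylic acetate); the stereocentres are untouched.

**Step 9**
Reactants: 15 (4S,6R,10E)-1-[(tert-butyldimethylsilyl)oxy]-4,6,12-trihydroxy-6,10-dimethyldodec-10-en-2-yn-7-one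
Product: 16 (2E,7R,9S)-12-[(tert-butyldimethylsilyl)oxy]-7,9-dihydroxy-3,7-dimethyl-6-oxododec-2-en-10-ynal
Conditions: [Cu(MeCN)4]OTf (5 mol%), 2,2'-bipyridine (5 mol%), TEMPO (5 mol%), N-methylimidazole (10 mol%), MeCN, air, rt
Reagents that add atoms: none
Why: Stahl copper/TEMPO aerobic oxidation is selective for the primary allylic alcohol over the secondary and tertiary ones and gives the E‑enal without isomerisation.

**Step 10**
Reactants: 16 (2E,7R,9S)-12-[(tert-butyldimethylsilyl)oxy]-7,9-dihydroxy-3,7-dimethyl-6-oxododec-2-en-10-ynal; 17 (2E)-2-methylbut-2-enoyl chloride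
Product: 18 (4S,6R,10E)-1-[(tert-butyldimethylsilyl)oxy]-6-hydroxy-6,10-dimethyl-7,12-dioxododec-10-en-2-yn-4-yl (2E)-2-methylbut-2-enoate
Conditions: 17 (1.5 equiv), pyridine, DMAP (10 mol%), CH2Cl2, 0 °C
Reagents that add atoms: none
Why: DMAP‑catalysed acylation esterifies the secondary propargylic C8 hydroxyl with retention while the tertiary C10 hydroxyl stays free; installing the tiglate now also prevents O8 from lactonising onto the C12 ester formed in step 11.

**Step 11**
Reactants: 18 (4S,6R,10E)-1-[(tert-butyldimethylsilyl)oxy]-6-hydroxy-6,10-dimethyl-7,12-dioxododec-10-en-2-yn-4-yl (2E)-2-methylbut-2-enoate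
Product: 19 methyl (2E)-3-[(tert-butyldimethylsilyl)oxy]-2-[(3S,5R)-5-methyl-5-[(4E)-4-methyl-6-oxohex-4-enoyl]-3-{[(2E)-2-methylbut-2-enoyl]oxy}oxolan-2-ylidene]propanoate
Conditions: PdCl2(MeCN)2 (5 mol%), p-benzoquinone (1.5 equiv), CO (1 atm), MeOH, −10 to 0 °C
Reagents that add atoms: carbon monoxide, [C-]#[O+]; methanol, CO
Why: Kato–Akita cyclisation–methoxycarbonylation in which divalent palladium activates the alkyne, the tertiary hydroxyl attacks C7 by 5‑exo‑dig anti‑oxypalladation, and CO insertion with methanolysis of the vinylpalladium gives the β‑alkoxyacrylate with CO2Me trans to the ring oxygen (benzoquinone reoxidises zerovalent palladium); C8 and C10 are untouched.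

**Step 12**
Reactants: 19 methyl (2E)-3-[(tert-butyldimethylsilyl)oxy]-2-[(3S,5R)-5-methyl-5-[(4E)-4-methyl-6-oxohex-4-enoyl]-3-{[(2E)-2-methylbut-2-enoyl]oxy}oxolan-2-ylidene]propanoate
Product: 20 methyl (2Z)-3-bromo-2-[(3S,5R)-5-methyl-5-[(4E)-4-methyl-6-oxohex-4-enoyl]-3-{[(2E)-2-methylbut-2-enoyl]oxy}oxolan-2-ylidene]propanoate
Conditions: Ph3PBr2 (1.3 equiv), CH2Cl2, 0 °C
Reagents that add atoms: dibromotriphenylphosphorane, BrP(Br)(c1ccccc1)(c1ccccc1)c1ccccc1
Why: Dibromotriphenylphosphorane converts the primary allylic silyl ether directly into the bromide (oxyphosphonium formation, then bromide SN2) at a temperature the enal tolerates; the alkene geometry is kept (the descriptor becomes Z only through the priority change).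

**Step 13**
Reactants: 20 methyl (2Z)-3-bromo-2-[(3S,5R)-5-methyl-5-[(4E)-4-methyl-6-oxohex-4-enoyl]-3-{[(2E)-2-methylbut-2-enoyl]oxy}oxolan-2-ylidene]propanoate
Product: 23 deoxy lactone (6R,7S,8S,10R; the 4E‑alkene analogue of the target), via allylchromium dichloride 21 (not isolated), via hydroxy ester 22 (not isolated)
Conditions: CrCl2 (8 equiv), THF, rt, slow addition of 20 (final 0.003 M); then 40 °C
Reagents that add atoms: none
Why: Proposed new method: insertion of divalent chromium into the allylic C–Br bond turns the acrylate β‑carbon C7 (normally an acceptor) into the γ‑terminus of a 2‑(methoxycarbonyl)allylchromium, an ester homoenolate equivalent, which adds to the enal carbon C6 through a closed chair transition state (ring oxygen pseudo‑axial as fixed by the Z‑allyl geometry, C5 equatorial, the tether forcing attack on the oxolane face syn to the C10 acyl arm and anti to the C8 ester), setting C7 as S and C6 as R, after which the chromium alkoxide lactonises onto the methyl ester; the closest known reaction type is the intramolecular Nozaki–Hiyama–Kishi 2‑(alkoxycarbonyl)allylation–lactonisation used to close ten‑membered germacranolide rings.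

**Step 14**
Reactants: 23 deoxy lactone (6R,7S,8S,10R; 4E)
Product: 24 target CNP0281419.1
Conditions: mCPBA (1.1 equiv), NaHCO3, CH2Cl2, 0 °C
Reagents that add atoms: 3-chloroperbenzoic acid, O=C(OO)c1cccc(Cl)c1
Why: Prilezhaev epoxidation of the only electron‑rich alkene; the inner face of the E‑cycloalkene is blocked by the ring and A(1,3) strain with the C4 methyl holds H6 in the alkene plane, so oxygen is delivered to the outer face syn to O6, giving the 4R,5R epoxide.

**Compound list**
1 | geranyl acetate, (2E)-3,7-dimethylocta-2,6-dien-1-yl acetate | CC(C)=CCC/C(C)=C/COC(C)=O | starting material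
2 | (2E)-5-(5,5-dimethyl-1,2,4-trioxolan-3-yl)-3-methylpent-2-en-1-yl acetate (secondary ozonide, racemic) | CC(=O)OC/C=C(C)/CCC1OOC(C)(C)O1 | intermediate
3 | (2E)-3-methyl-6-oxohex-2-en-1-yl acetate | CC(=O)OC/C=C(C)/CCC=O | intermediate
4 | ethyl vinyl ether | C=COCC | starting material
5 | (2E)-7-ethoxy-6-hydroxy-3-methylocta-2,7-dien-1-yl acetate (racemic) | CCOC(=C)C(O)CC/C(C)=C/COC(C)=O | intermediate
6 | (2E)-6-hydroxy-3-methyl-7-oxooct-2-en-1-yl acetate (racemic) | CC(=O)C(O)CC/C(C)=C/COC(C)=O | intermediate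
7 | (2E)-3-methyl-6,7-dioxooct-2-en-1-yl acetate | CC(=O)C(=O)CC/C(C)=C/COC(C)=O | intermediate
8 | tert-butyldimethyl(prop-2-yn-1-yloxy)silane | C#CCO[Si](C)(C)C(C)(C)C | starting material
9 | acetyl chloride | CC(Cl)=O | starting material
10 | 5-[(tert-butyldimethylsilyl)oxy]pent-3-yn-2-one | CC(=O)C#CCO[Si](C)(C)C(C)(C)C | intermediate
11 | tert-butyldimethyl({4-[(trimethylsilyl)oxy]pent-4-en-2-yn-1-yl}oxy)silane | C=C(O[Si](C)(C)C)C#CCO[Si](C)(C)C(C)(C)C | intermediate
12 | (2E,7R)-12-[(tert-butyldimethylsilyl)oxy]-3,7-dimethyl-6,9-dioxo-7-[(trimethylsilyl)oxy]dodec-2-en-10-yn-1-yl acetate | CC(=O)OC/C=C(C)/CCC(=O)[C@@](O[Si](C)(C)C)(C)CC(=O)C#CCO[Si](C)(C)C(C)(C)C | intermediate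
13 | (2E,7R)-12-[(tert-butyldimethylsilyl)oxy]-7-hydroxy-3,7-dimethyl-6,9-dioxododec-2-en-10-yn-1-yl acetate | CC(=O)OC/C=C(C)/CCC(=O)[C@@](O)(C)CC(=O)C#CCO[Si](C)(C)C(C)(C)C | intermediate
14 | (2E,7R,9S)-12-[(tert-butyldimethylsilyl)oxy]-7,9-dihydroxy-3,7-dimethyl-6-oxododec-2-en-10-yn-1-yl acetate | CC(=O)OC/C=C(C)/CCC(=O)[C@@](O)(C)C[C@H](O)C#CCO[Si](C)(C)C(C)(C)C | intermediate
15 | (4S,6R,10E)-1-[(tert-butyldimethylsilyl)oxy]-4,6,12-trihydroxy-6,10-dimethyldodec-10-en-2-yn-7-one | OC/C=C(C)/CCC(=O)[C@@](O)(C)C[C@H](O)C#CCO[Si](C)(C)C(C)(C)C | intermediate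
16 | (2E,7R,9S)-12-[(tert-butyldimethylsilyl)oxy]-7,9-dihydroxy-3,7-dimethyl-6-oxododec-2-en-10-ynal | O=C/C=C(C)/CCC(=O)[C@@](O)(C)C[C@H](O)C#CCO[Si](C)(C)C(C)(C)C | intermediate
17 | (2E)-2-methylbut-2-enoyl chloride (tigloyl chloride) | C/C=C(\C)C(Cl)=O | starting material
18 | (4S,6R,10E)-1-[(tert-butyldimethylsilyl)oxy]-6-hydroxy-6,10-dimethyl-7,12-dioxododec-10-en-2-yn-4-yl (2E)-2-methylbut-2-enoate | O=C/C=C(C)/CCC(=O)[C@@](O)(C)C[C@H](OC(=O)/C(C)=C/C)C#CCO[Si](C)(C)C(C)(C)C | intermediate
19 | methyl (2E)-3-[(tert-butyldimethylsilyl)oxy]-2-[(3S,5R)-5-methyl-5-[(4E)-4-methyl-6-oxohex-4-enoyl]-3-{[(2E)-2-methylbut-2-enoyl]oxy}oxolan-2-ylidene]propanoate | O=C/C=C(C)/CCC(=O)[C@@]1(C)C[C@H](OC(=O)/C(C)=C/C)/C(=C(/CO[Si](C)(C)C(C)(C)C)C(=O)OC)O1 | intermediate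
20 | methyl (2Z)-3-bromo-2-[(3S,5R)-5-methyl-5-[(4E)-4-methyl-6-oxohex-4-enoyl]-3-{[(2E)-2-methylbut-2-enoyl]oxy}oxolan-2-ylidene]propanoate | O=C/C=C(C)/CCC(=O)[C@@]1(C)C[C@H](OC(=O)/C(C)=C/C)/C(=C(/CBr)C(=O)OC)O1 | intermediate
21 | allylchromium dichloride (trivalent chromium) formed from 20 by replacing Br with CrCl2 | O=C/C=C(C)/CCC(=O)[C@@]1(C)C[C@H](OC(=O)/C(C)=C/C)/C(=C(/C[Cr](Cl)Cl)C(=O)OC)O1 | intermediate
22 | methyl 2-[(1R,2R,3E,8R,10S)-2-hydroxy-4,8-dimethyl-10-{[(2E)-2-methylbut-2-enoyl]oxy}-7-oxo-11-oxabicyclo[6.2.1]undec-3-en-1-yl]prop-2-enoate | C=C(C(=O)OC)[C@]12O[C@](C)(C[C@@H]1OC(=O)/C(C)=C/C)C(=O)CC/C(C)=C/[C@H]2O | intermediate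
23 | deoxy lactone: the (6R,7S,8S,10R)-configured 4E‑alkene analogue of the target (C4=C5 in place of the epoxide) | C=C1C(=O)O[C@@H]2/C=C(C)/CCC(=O)[C@@]3(C)C[C@H](OC(=O)/C(C)=C/C)[C@@]12O3 | intermediate
24 | CNP0281419.1, (4R,5R,6R,7S,8S,10R) | C=C1C(=O)O[C@@H]2[C@H]3O[C@]3(C)CCC(=O)[C@@]3(C)C[C@H](OC(=O)/C(C)=C/C)[C@@]12O3 | target

**Step count and weak points**
Total step count: 14. Longest linear sequence: 12 (steps 1–3, then 6–14, from geranyl acetate).

Most likely to fail, first: step 13. The nine‑membered closure competes with oligomerisation and protodemetalation, and the C6 configuration rests on the chair model. The fallback sets out from 20 and replaces reductive metalation by a fluoride‑triggered intramolecular Hosomi–Sakurai reaction. Silylation catalysed by zerovalent palladium (Pd(PPh3)4, Me3SiSiMe3, THF, 50 °C) gives methyl (2Z)-2-[(3S,5R)-5-methyl-5-[(4E)-4-methyl-6-oxohex-4-enoyl]-3-{[(2E)-2-methylbut-2-enoyl]oxy}oxolan-2-ylidene]-3-(trimethylsilyl)propanoate F1. Anhydrous Bu4NF in THF at high dilution then releases the allyl nucleophile, which adds through C7 to the enal to give hydroxy ester 22. Lactonisation of 22 rejoins the route at 23.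

Second: step 11. The propargylic tiglate carbonyl may compete with the tertiary hydroxyl for the activated alkyne, the vinylpalladium may lose the silyloxy group, or 6‑endo closure may intrude. The fallback sets out from 18 and separates ring closure from carbonylation. Iodine with NaHCO3 in MeCN effects 5‑exo‑dig anti iodoetherification to (3S,5R)-2-[(1E)-2-[(tert-butyldimethylsilyl)oxy]-1-iodoethylidene]-5-methyl-5-[(4E)-4-methyl-6-oxohex-4-enoyl]oxolan-3-yl (2E)-2-methylbut-2-enoate F2. Methoxycarbonylation with zerovalent palladium (Pd(PPh3)4, CO, MeOH, Et3N) then replaces iodine by CO2Me with retention and returns to 19.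

Third: step 14. The facial selectivity depends on the ring conformation, and the strained E‑alkene may react sluggishly or unselectively. The fallback sets out from 22, obtained by quenching step 13 cold with aqueous NH4Cl and omitting the warming, so that the C6 hydroxyl stays free. Hydroxyl‑directed epoxidation (VO(acac)2, t-BuOOH, CH2Cl2, 0 °C) delivers oxygen syn to that hydroxyl (the threo preference of A(1,3)‑strained allylic alcohols) and gives the (4R,5R)-4,5-epoxide of hydroxy ester 22 F3. Lactonisation with catalytic PPTS then gives 24.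

**Further compounds**
F1 | step 13 | methyl (2Z)-2-[(3S,5R)-5-methyl-5-[(4E)-4-methyl-6-oxohex-4-enoyl]-3-{[(2E)-2-methylbut-2-enoyl]oxy}oxolan-2-ylidene]-3-(trimethylsilyl)propanoate | O=C/C=C(C)/CCC(=O)[C@@]1(C)C[C@H](OC(=O)/C(C)=C/C)/C(=C(/C[Si](C)(C)C)C(=O)OC)O1
F2 | step 11 | (3S,5R)-2-[(1E)-2-[(tert-butyldimethylsilyl)oxy]-1-iodoethylidene]-5-methyl-5-[(4E)-4-methyl-6-oxohex-4-enoyl]oxolan-3-yl (2E)-2-methylbut-2-enoate | O=C/C=C(C)/CCC(=O)[C@@]1(C)C[C@H](OC(=O)/C(C)=C/C)/C(=C(/CO[Si](C)(C)C(C)(C)C)I)O1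
F3 | step 14 | (4R,5R)-4,5-epoxide of hydroxy ester 22 (methyl 2-substituted prop-2-enoate with free C6 hydroxyl) | C=C(C(=O)OC)[C@]12O[C@](C)(C[C@@H]1OC(=O)/C(C)=C/C)C(=O)CC[C@@]3(C)O[C@@H]3[C@H]2O
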